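**Plan**
- Retrosynthesis: first the fourteen benzyl ethers; then O1–C2 and C3–C4 of ring C of the lower unit, cut together, giving an o-quinone methide on the lower ring A and a (Z)-enol gallate; then the C4–C6 interflavan bond, giving phloroglucinol and an epicatechin C4 cation.
- Enabling feature: O1–C8a–C4a–C4 of the lower unit is an ortho-hydroxybenzyl array, i.e. a latent O=C–C=CH2 heterodiene. The cis C2-aryl/C3-acyloxy pair is a (Z)-β-acyloxystyrene whose para-oxygenated ring B polarises the alkene so that C3 bonds to C4 and C2 to O1.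
- Forward: epicatechin → benzylated, 3-O-galloylated C4 electrophile → C-arylation of threefold-symmetric phloroglucinol (no regiochemistry) → oxygen differentiation, ortho-formylation, reduction → ring C of the lower unit closed last by [4+2] → hydrogenolysis. The enol gallate comes in two steps from an aldehyde.
- The 4→6 constitution is fixed by which phenol oxygen is left free (the one para to the interflavan bond), not by a C–C bond-forming selectivity.
- Stereochemistry: upper C2/C3 from (−)-epicatechin; upper C4 by attack anti to the 3-acyloxy group; lower C2/C3 cis from the Z alkene, absolute sense from a chiral Brønsted acid.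

Key step: step 12

Assumption: compounds 1, 4, 6 and 13 are bought; the hand of the phosphoramide that furnishes the 2R,3R lower unit is the one used in step 12.

**Step 1**
Reactants: 1 (−)-epicatechin
Product: 2 5,7,3',4'-tetra-O-benzyl-(−)-epicatechin (2R,3R; 3-OH free)
Conditions: BnBr, K2CO3, DMF, 0 °C → rt
Reagents that add atoms: benzyl bromide, BrCc1ccccc1
Why: Williamson etherification in which carbonate deprotonates only the four phenols, so the secondary 3-OH stays free and no stereocentre is touched.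

**Step 2**
Reactants: 2 5,7,3',4'-tetra-O-benzyl-(−)-epicatechin
Product: 3 5,7,3',4'-tetra-O-benzyl-4β-(2-ethoxyethoxy)epicatechin (2,3-cis-3,4-trans)
Conditions: DDQ, 2-ethoxyethanol, CH2Cl2, rt
Reagents that add atoms: 2-ethoxyethanol, CCOCCO
Why: DDQ benzylic oxidation (hydride abstraction at C4, stabilised by the 5,7-dioxygenated ring A) with capture of the cation by the alcohol anti to the 3-OH, which sets the 4β configuration.

**Step 3**
Reactants: 3 5,7,3',4'-tetra-O-benzyl-4β-(2-ethoxyethoxy)epicatechin; 4 3,4,5-tris(benzyloxy)benzoic acid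
Product: 5 5,7,3',4'-tetra-O-benzyl-4β-(2-ethoxyethoxy)epicatechin 3-O-(3,4,5-tri-O-benzylgallate)
Conditions: DCC, DMAP, CH2Cl2, rt
Reagents that add atoms: none
Why: Steglich esterification of the secondary 3-OH through the acylpyridinium ion, with retention at C3 because only the O–H bond reacts.

**Step 4**
Reactants: 5 the 4β-(2-ethoxyethoxy) 3-O-gallate; 6 phloroglucinol
Product: 7 5,7,3',4'-tetra-O-benzyl-4β-(2,4,6-trihydroxyphenyl)epicatechin 3-O-(3,4,5-tri-O-benzylgallate)
Conditions: 6 (10 equiv), Me3SiOTf (0.2 equiv), THF/CH2Cl2, −78 → −40 °C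
Reagents that add atoms: none
Why: Lewis acid-promoted Friedel–Crafts arylation of the C4 cation, where the threefold symmetry of 6 removes any regiochemical question, the excess suppresses double alkylation, and attack anti to the participating 3-acyloxy group should give the 3,4-trans (4β) stereocentre.

**Step 5**
Reactants: 7 the 4β-(2,4,6-trihydroxyphenyl) adduct
Product: 8 5,7,3',4'-tetra-O-benzyl-4β-[2,6-dihydroxy-4-(triisopropylsilyloxy)phenyl]epicatechin 3-O-(3,4,5-tri-O-benzylgallate)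
Conditions: i-Pr3SiCl (1.05 equiv), imidazole, DMF, −20 °C → rt
Reagents that add atoms: triisopropylsilyl chloride, CC(C)[Si](Cl)(C(C)C)C(C)C
Why: silylation of the least hindered phenol (the one para to the flavan C4, flanked by two ring hydrogens), with silyl transfer between phenols under imidazole expected to drive the mixture to this isomer.

**Step 6**
Reactants: 8 the para-silyl ether
Product: 9 5,7,3',4'-tetra-O-benzyl-4β-[2,6-bis(benzyloxy)-4-(triisopropylsilyloxy)phenyl]epicatechin 3-O-(3,4,5-tri-O-benzylgallate)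
Conditions: BnBr, K2CO3, Bu4NI (cat.), acetone, 50 °C
Reagents that add atoms: benzyl bromide, BrCc1ccccc1
Why: Williamson etherification of the two remaining phenols under anhydrous carbonate conditions that the aryl triisopropylsilyl ether and the gallate ester should tolerate.

**Step 7**
Reactants: 9 the bis(benzyl) silyl ether
Product: 10 5,7,3',4'-tetra-O-benzyl-4β-[2,6-bis(benzyloxy)-4-hydroxyphenyl]epicatechin 3-O-(3,4,5-tri-O-benzylgallate)
Conditions: Bu4NF, AcOH, THF, 0 °C
Reagents that add atoms: none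
Why: buffered fluoride desilylation frees the single phenol, which is the oxygen that becomes O1 of the lower unit, without ester cleavage.

**Step 8**
Reactants: 10 the mono-phenol
Product: 11 5,7,3',4'-tetra-O-benzyl-4β-[2,6-bis(benzyloxy)-3-formyl-4-hydroxyphenyl]epicatechin 3-O-(3,4,5-tri-O-benzylgallate)
Conditions: MgCl2, Et3N, (CH2O)n, THF, reflux
Reagents that add atoms: formaldehyde (as paraformaldehyde), C=O
Why: magnesium phenoxide-directed ortho-formylation (Casnati–Skattebøl) acts only ortho to the one free phenol, so the other benzyloxy-arene rings are left alone, and the two ortho positions are equivalent by rotation about the C4–aryl bond.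

**Step 9**
Reactants: 11 the salicylaldehyde
Product: 12 5,7,3',4'-tetra-O-benzyl-4β-[2,6-bis(benzyloxy)-4-hydroxy-3-(hydroxymethyl)phenyl]epicatechin 3-O-(3,4,5-tri-O-benzylgallate)
Conditions: NaBH4, THF/MeOH, −20 °C; pH 7 work-up, used crude
Reagents that add atoms: none
Why: borohydride reduction of the aldehyde to the ortho-hydroxybenzyl alcohol at low temperature, where the gallate ester is inert.

**Step 10**
Reactants: 13 3,4-bis(benzyloxy)benzaldehyde
Product: 14 1,2-bis(benzyloxy)-4-ethynylbenzene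
Conditions: dimethyl (1-diazo-2-oxopropyl)phosphonate, K2CO3, MeOH, rt
Reagents that add atoms: dimethyl (1-diazo-2-oxopropyl)phosphonate, CC(=O)C(=[N+]=[N-])P(=O)(OC)OC
Why: Seyferth–Gilbert homologation in the Ohira–Bestmann form (olefination, loss of N2 and 1,2-shift of the alkylidene carbene) turns the aldehyde into the terminal alkyne.

**Step 11**
Reactants: 14 1,2-bis(benzyloxy)-4-ethynylbenzene; 4 3,4,5-tris(benzyloxy)benzoic acid
Product: 15 (Z)-2-[3,4-bis(benzyloxy)phenyl]ethenyl 3,4,5-tris(benzyloxy)benzoate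
Conditions: Ru(η3-CH2C(CH3)CH2)2(Ph2P(CH2)4PPh2) (5 mol %), toluene, 65 °C
Reagents that add atoms: none
Why: anti-Markovnikov hydro-acyloxylation of a terminal alkyne with a divalent ruthenium catalyst through a ruthenium vinylidene, in which carboxylate attack at the vinylidene carbon and protonolysis amount to trans addition and should give the Z enol ester.

**Step 12**
Reactants: 12 the ortho-hydroxybenzyl alcohol; 15 the (Z)-enol gallate
Product: 17 5,7,3',4'-tetra-O-benzylepicatechin-(4β→6)-5,7,3',4'-tetra-O-benzylepicatechin 3,3'-bis-O-(3,4,5-tri-O-benzylgallate) (lower unit 2R,3R), via o-quinone methide 16 (not isolated)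
Conditions: the appropriate enantiomer of 3,3'-bis(2,4,6-triisopropylphenyl)-1,1'-binaphthalene-2,2'-diyl N-(trifluoromethylsulfonyl)phosphoramide (10 mol %), 15 (2.5 equiv), 5 Å MS, toluene, −40 °C, slow addition of 12
Reagents that add atoms: none
Why: Proposed new method: the strong chiral Brønsted acid dehydrates 12 to the o-quinone methide 16, held as a hydrogen-bonded contact ion pair through its carbonyl oxygen, and 15 adds across the O=C–C=CH2 heterodiene in an inverse-electron-demand, concerted but asynchronous [4π+2π] cycloaddition in which the C4–C3 bond leads and the O1–C2 bond follows; the closest known reaction type is the chiral N-triflylphosphoramide- or phosphoric acid-catalysed hetero-Diels–Alder reaction of o-quinone methides generated in situ with styrenes to give 2-arylchromans, here extended to a β-acyloxystyrene and to a methide carbon without substituent. Ring C of the lower unit is closed by this [4+2] cycloaddition (in the stepwise limit a conjugate addition followed by 6-exo-trig attack of the phenolic oxygen on the para-benzyloxybenzyl cation). C2 and C3 arise cis because the Z alkene adds suprafacially and ring closure should outrun bond rotation, and their absolute 2R,3R sense is set by the catalyst, which shields one face of the bound quinone methide while the endo approach stacks ring B over the methide ring, so that a single alkene face is used. Regiochemistry needs C3 to bond to the CH2 and C2 to oxygen, which the para-benzyloxy group of ring B secures by making the aryl-bearing carbon the cation-stabilising end while the ester attenuates donation from the enol oxygen; the 4→6 constitution needs the oxygen para to the interflavan bond to close the ring, which is secured because both oxygens flanking the interflavan carbon are benzylated. Chemoselectivity over Friedel–Crafts capture of 16 by the benzyloxy-arene rings is sought through slow addition of 12, excess 15 and low temperature.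

**Step 13**
Reactants: 17 the tetradeca-O-benzyl dimer
Product: 18 procyanidin B-5 3,3'-di-O-gallate
Conditions: H2 (1 atm), Pd(OH)2/C, THF/MeOH/H2O, rt
Reagents that add atoms: none
Why: hydrogenolysis of the fourteen benzyl ethers under neutral conditions that leave the esters, the flavan C2–O bonds, the interflavan bond and all five stereocentres untouched.

**Compound list**
1 | (−)-epicatechin | O[C@@H]1Cc2c(O)cc(O)cc2O[C@@H]1c1ccc(O)c(O)c1 | starting material
2 | 5,7,3',4'-tetra-O-benzyl-(−)-epicatechin | O[C@@H]1Cc2c(OCc3ccccc3)cc(OCc3ccccc3)cc2O[C@@H]1c1ccc(OCc2ccccc2)c(OCc2ccccc2)c1 | intermediate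
3 | 5,7,3',4'-tetra-O-benzyl-4β-(2-ethoxyethoxy)epicatechin | O[C@@H]1[C@@H](OCCOCC)c2c(OCc3ccccc3)cc(OCc3ccccc3)cc2O[C@@H]1c1ccc(OCc2ccccc2)c(OCc2ccccc2)c1 | intermediate
4 | 3,4,5-tris(benzyloxy)benzoic acid | OC(=O)c1cc(OCc2ccccc2)c(OCc2ccccc2)c(OCc2ccccc2)c1 | starting material
5 | 5,7,3',4'-tetra-O-benzyl-4β-(2-ethoxyethoxy)epicatechin 3-O-(3,4,5-tri-O-benzylgallate) | O=C(O[C@@H]1[C@@H](OCCOCC)c2c(OCc3ccccc3)cc(OCc3ccccc3)cc2O[C@@H]1c1ccc(OCc2ccccc2)c(OCc2ccccc2)c1)c1cc(OCc2ccccc2)c(OCc2ccccc2)c(OCc2ccccc2)c1 | intermediate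
6 | phloroglucinol | Oc1cc(O)cc(O)c1 | starting material
7 | 5,7,3',4'-tetra-O-benzyl-4β-(2,4,6-trihydroxyphenyl)epicatechin 3-O-(3,4,5-tri-O-benzylgallate) | O=C(O[C@@H]1[C@@H](c2c(O)cc(O)cc2O)c2c(OCc3ccccc3)cc(OCc3ccccc3)cc2O[C@@H]1c1ccc(OCc2ccccc2)c(OCc2ccccc2)c1)c1cc(OCc2ccccc2)c(OCc2ccccc2)c(OCc2ccccc2)c1 | intermediate
8 | 4β-[2,6-dihydroxy-4-(triisopropylsilyloxy)phenyl] analogue of 7 | O=C(O[C@@H]1[C@@H](c2c(O)cc(O[Si](C(C)C)(C(C)C)C(C)C)cc2O)c2c(OCc3ccccc3)cc(OCc3ccccc3)cc2O[C@@H]1c1ccc(OCc2ccccc2)c(OCc2ccccc2)c1)c1cc(OCc2ccccc2)c(OCc2ccccc2)c(OCc2ccccc2)c1 | intermediate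
9 | 4β-[2,6-bis(benzyloxy)-4-(triisopropylsilyloxy)phenyl] analogue of 7 | O=C(O[C@@H]1[C@@H](c2c(OCc3ccccc3)cc(O[Si](C(C)C)(C(C)C)C(C)C)cc2OCc2ccccc2)c2c(OCc3ccccc3)cc(OCc3ccccc3)cc2O[C@@H]1c1ccc(OCc2ccccc2)c(OCc2ccccc2)c1)c1cc(OCc2ccccc2)c(OCc2ccccc2)c(OCc2ccccc2)c1 | intermediate
10 | 4β-[2,6-bis(benzyloxy)-4-hydroxyphenyl] analogue of 7 | O=C(O[C@@H]1[C@@H](c2c(OCc3ccccc3)cc(O)cc2OCc2ccccc2)c2c(OCc3ccccc3)cc(OCc3ccccc3)cc2O[C@@H]1c1ccc(OCc2ccccc2)c(OCc2ccccc2)c1)c1cc(OCc2ccccc2)c(OCc2ccccc2)c(OCc2ccccc2)c1 | intermediate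
11 | 4β-[2,6-bis(benzyloxy)-3-formyl-4-hydroxyphenyl] analogue of 7 | O=C(O[C@@H]1[C@@H](c2c(OCc3ccccc3)c(C=O)c(O)cc2OCc2ccccc2)c2c(OCc3ccccc3)cc(OCc3ccccc3)cc2O[C@@H]1c1ccc(OCc2ccccc2)c(OCc2ccccc2)c1)c1cc(OCc2ccccc2)c(OCc2ccccc2)c(OCc2ccccc2)c1 | intermediate
12 | 4β-[2,6-bis(benzyloxy)-4-hydroxy-3-(hydroxymethyl)phenyl] analogue of 7 | O=C(O[C@@H]1[C@@H](c2c(OCc3ccccc3)c(CO)c(O)cc2OCc2ccccc2)c2c(OCc3ccccc3)cc(OCc3ccccc3)cc2O[C@@H]1c1ccc(OCc2ccccc2)c(OCc2ccccc2)c1)c1cc(OCc2ccccc2)c(OCc2ccccc2)c(OCc2ccccc2)c1 | intermediate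
13 | 3,4-bis(benzyloxy)benzaldehyde | O=Cc1ccc(OCc2ccccc2)c(OCc2ccccc2)c1 | starting material
14 | 1,2-bis(benzyloxy)-4-ethynylbenzene | C#Cc1ccc(OCc2ccccc2)c(OCc2ccccc2)c1 | intermediate
15 | (Z)-2-[3,4-bis(benzyloxy)phenyl]ethenyl 3,4,5-tris(benzyloxy)benzoate | O=C(O/C=C\c1ccc(OCc2ccccc2)c(OCc2ccccc2)c1)c1cc(OCc2ccccc2)c(OCc2ccccc2)c(OCc2ccccc2)c1 | intermediate
16 | o-quinone methide: 4β-[2,6-bis(benzyloxy)-3-methylidene-4-oxocyclohexa-1,5-dien-1-yl] analogue of 7 | O=C(O[C@@H]1[C@@H](C2=C(OCc3ccccc3)C(=C)C(=O)C=C2OCc2ccccc2)c2c(OCc3ccccc3)cc(OCc3ccccc3)cc2O[C@@H]1c1ccc(OCc2ccccc2)c(OCc2ccccc2)c1)c1cc(OCc2ccccc2)c(OCc2ccccc2)c(OCc2ccccc2)c1 | intermediate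
17 | tetradeca-O-benzyl procyanidin B-5 3,3'-di-O-gallate | O=C(O[C@@H]1[C@@H](c2c(OCc3ccccc3)cc3c(c2OCc2ccccc2)C[C@@H](OC(=O)c2cc(OCc4ccccc4)c(OCc4ccccc4)c(OCc4ccccc4)c2)[C@@H](c2ccc(OCc4ccccc4)c(OCc4ccccc4)c2)O3)c2c(OCc3ccccc3)cc(OCc3ccccc3)cc2O[C@@H]1c1ccc(OCc2ccccc2)c(OCc2ccccc2)c1)c1cc(OCc2ccccc2)c(OCc2ccccc2)c(OCc2ccccc2)c1 | intermediate
18 | procyanidin B-5 3,3'-di-O-gallate | O=C(O[C@@H]1[C@@H](c2c(O)cc3c(c2O)C[C@@H](OC(=O)c2cc(O)c(O)c(O)c2)[C@@H](c2ccc(O)c(O)c2)O3)c2c(O)cc(O)cc2O[C@@H]1c1ccc(O)c(O)c1)c1cc(O)c(O)c(O)c1 | target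

**Count**
Total steps: 13. Longest linear sequence: 11 (steps 1–9, 12, 13).

**Steps most likely to fail**

Step 12. The quinone methide may be consumed by Friedel–Crafts capture or oligomerisation before the moderately nucleophilic enol ester adds. A stepwise ionic pathway may erode the cis relationship. The catalyst may discriminate the alkene faces poorly. The fallback is the known C8-blocked interflavan coupling; it sets out from 2 and 5 and comes back at 18. Compound 2 is brominated with N-bromosuccinimide in CH2Cl2 to 8-bromo-5,7,3',4'-tetra-O-benzylepicatechin F1. F1 is esterified with 4 (DCC, DMAP) to 8-bromo-5,7,3',4'-tetra-O-benzylepicatechin 3-O-(3,4,5-tri-O-benzylgallate) F2. Electrophile 5 is then condensed with an excess of F2 (Me3SiOTf, CH2Cl2, −78 °C); with C8 blocked the C4 cation is taken up at C6, anti to the 3-acyloxy group, to give the 8-bromo tetradeca-O-benzyl dimer F3. Hydrogenolysis (H2, Pd(OH)2/C, Et3N, THF/MeOH/H2O) removes the benzyl groups and the bromine and gives 18.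

Step 5. Silylation may show poor site selectivity between the para and the two ortho phenols, or run on to bis-silylation. The fallback brings the differentiated oxygen in with the nucleophile and blocks its neighbours; it sets out from 5 and comes back at 10. Commercial 3,5-bis(benzyloxy)phenol is dibrominated ortho to the hydroxyl (N-bromosuccinimide, 2 equiv, cat. i-Pr2NH, CH2Cl2) to 2,6-dibromo-3,5-bis(benzyloxy)phenol F4. Its only unsubstituted ring carbon, para to the hydroxyl, is alkylated by slow addition of 5 to excess F4 (Me3SiOTf, CH2Cl2, −40 °C), giving the 4β-[2,6-bis(benzyloxy)-3,5-dibromo-4-hydroxyphenyl] adduct F5. Radical debromination (Bu3SnH, AIBN, toluene, 90 °C) gives 10.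

Step 9. Hydride may over-reduce the aldehyde to the methyl arene through conjugate addition to a quinone methide formed from the borate, and the electron-rich product may self-condense on isolation. The fallback avoids hydride and stores the alcohol in masked form; it sets out from 10 and comes back at 12. Phenol 10 is ortho-hydroxymethylated with PhB(OH)2 and (CH2O)n (cat. propionic acid, toluene, reflux, water removal) to the stable 2-phenyl-4H-1,3,2-benzodioxaborin F6. Just before the key step F6 is transesterified with 2,2-dimethylpropane-1,3-diol (THF, rt) to release 12.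

**Further compounds**
F1 | step 12 | 8-bromo-5,7,3',4'-tetra-O-benzylepicatechin | O[C@@H]1Cc2c(OCc3ccccc3)cc(OCc3ccccc3)c(Br)c2O[C@@H]1c1ccc(OCc2ccccc2)c(OCc2ccccc2)c1
F2 | step 12 | 8-bromo-5,7,3',4'-tetra-O-benzylepicatechin 3-O-(3,4,5-tri-O-benzylgallate) | O=C(O[C@@H]1Cc2c(OCc3ccccc3)cc(OCc3ccccc3)c(Br)c2O[C@@H]1c1ccc(OCc2ccccc2)c(OCc2ccccc2)c1)c1cc(OCc2ccccc2)c(OCc2ccccc2)c(OCc2ccccc2)c1
F3 | step 12 | 8-bromo (lower unit) tetradeca-O-benzyl procyanidin B-5 3,3'-di-O-gallate | O=C(O[C@@H]1[C@@H](c2c(OCc3ccccc3)c(Br)c3c(c2OCc2ccccc2)C[C@@H](OC(=O)c2cc(OCc4ccccc4)c(OCc4ccccc4)c(OCc4ccccc4)c2)[C@@H](c2ccc(OCc4ccccc4)c(OCc4ccccc4)c2)O3)c2c(OCc3ccccc3)cc(OCc3ccccc3)cc2O[C@@H]1c1ccc(OCc2ccccc2)c(OCc2ccccc2)c1)c1cc(OCc2ccccc2)c(OCc2ccccc2)c(OCc2ccccc2)c1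
F4 | step 5 | 2,6-dibromo-3,5-bis(benzyloxy)phenol | Oc1c(Br)c(OCc2ccccc2)cc(OCc2ccccc2)c1Br
F5 | step 5 | 4β-[2,6-bis(benzyloxy)-3,5-dibromo-4-hydroxyphenyl] analogue of 7 | O=C(O[C@@H]1[C@@H](c2c(OCc3ccccc3)c(Br)c(O)c(Br)c2OCc2ccccc2)c2c(OCc3ccccc3)cc(OCc3ccccc3)cc2O[C@@H]1c1ccc(OCc2ccccc2)c(OCc2ccccc2)c1)c1cc(OCc2ccccc2)c(OCc2ccccc2)c(OCc2ccccc2)c1
F6 | step 9 | 4β-[5,7-bis(benzyloxy)-2-phenyl-4H-1,3,2-benzodioxaborin-6-yl] analogue of 7 | O=C(O[C@@H]1[C@@H](c2c(OCc3ccccc3)c3COB(c4ccccc4)Oc3cc2OCc2ccccc2)c2c(OCc3ccccc3)cc(OCc3ccccc3)cc2O[C@@H]1c1ccc(OCc2ccccc2)c(OCc2ccccc2)c1)c1cc(OCc2ccccc2)c(OCc2ccccc2)c(OCc2ccccc2)c1
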